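Its constants come from no measurement; the result is computed.

| flask | substrate | reagent | time | remark |
|---|---|---|---|---|
| south-west | 0.20 M | 0.160 M | 1.5 h | everything together in a closed stirred flask, run for 1.5 h |
| north | 0.20 M | 0.160 M |  | one stirred flow tank at steady state, fed with the mixture as stated, mean residence time 1.5 h |
| south | 0.20 M (fed, over 1.20 h) | 0.160 M | 1.5 h | all but substrate at the start; substrate goes in evenly over 1.20 h, the run ends at 1.5 h |
| north-east | 0.20 M | 0.160 M (fed, over 1.20 h) | 1.5 h | a stirred flask in which reagent is dosed at a steady rate over 1.20 h without added volume, worked up at 1.5 h |

    substrate + reagent → target (k1 = 0.046 L mol⁻¹ min⁻¹)
    2 substrate → side product (k2 = 0.038 L mol⁻¹ min⁻¹)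

- percentages count the substrate that a species holds: one side product counts as two
- a doubled species enters its step squared and goes two at a time
- the stated concentrations are those of everything mixed, before any reaction; amounts are the same in each set-up
- the feed brings no volume worth counting
- run time (south-west): 1.5 h

1. the set-up with the highest amount of target at the outlet or at the end, in percent of the substrate put in ("none" if the first two lie within 2 percentage points) (south-west / north / south / north-east / none)
2. amount of target at the outlet or at the end, in percent of the substrate put in, south-west
3. amount of target at the outlet or at the end, in percent of the substrate put in, north
4. amount of target at the outlet or at the end, in percent of the substrate put in, south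
5. amount of target at the outlet or at the end, in percent of the substrate put in, north-east

Substrate leaves by two doors, so I follow the fraction left and not the fraction made. Holding the charges in the rates (a pseudo-first-order view), the target step draws 0.442 h⁻¹ on the substrate and the pairing draws 0.912 h⁻¹, more than the target step. The first draw over both together is 32.6%, the target's share of the substrate consumed.

For the south-west batch I reckon a fraction left of 13.1%, and the share of the substrate gone gives 28.3%. For the north tank I take the fraction left as one over one plus draw times residence time, giving 21.9%. In south the dosed substrate stays on average the run less half the dosing time, 0.900 h, giving 23.0%. In north-east the reagent dosed so far averages 60.0% of its charge over the run, uptake not counted, so I cut its draw to 0.265 h⁻¹, which gives 18.7%. My pick is south-west.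

The forecast says 28%, 22.5%, 23.2% and 16.5% in that order, with south-west best, and of the slow feed in south it says “it loses too much reaction time”. Its north-east figure is lower than mine.

The flasks give 28.2%, 22.5%, 23.2% and 16.5%, and south-west is best. At the end of south-west 29.2% substrate stands, more than my fraction left, and target holds 39.8% of what went, more than the starting share I carried through the run, so my close batch figure joins two opposite misses. Left ten times as long, south passes south-west, 50.2% against 47.1%, and that reverses the forecast's order of the two.

A neighbour of north-east takes 0.40 M of reagent, dosed the same way. Its draw becomes 0.662 h⁻¹, its share 42.1% and its fraction left 9.43%, so I expect 38.1% target. That flask gives 34.9% target, with 44.5% side product and 21% of the substrate still there.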